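The readings stem from a simulated flask with constants of no real substance; the scatter is artificial.

At the last reading, 120 min in, the starting material stands at 1.3% in oak, 4.0% in maple and 3.4% in larch, each with a scatter of 1 percentage point. These readings follow no order in the scavenger, although its charge grows 3.88-fold from oak to larch and the oak-to-larch gap of 2.1 points stays under the margin. So I leave the scavenger out of my reckoning, try the loss as first order in the fraction of starting material left, and take the mean of these readings, 2.90%, for every charge.

| flask | starting material | scavenger | protic impurity | remark | time |
|---|---|---|---|---|---|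
| oak | 13 mM | 0.49 equiv | 13 mM | run made earlier |  |
| maple | 13 mM | 0.98 equiv | 13 mM | run made earlier |  |
| larch | 13 mM | 1.9 equiv | 13 mM | run made earlier |  |
| grey | 13 mM | 2.00 equiv | 13.0 mM |  | 2.0 h |
| red | 13 mM | 0.500 equiv | 13.0 mM |  | 2.0 h |
| blue | 13 mM | 1.00 equiv | 13.0 mM |  | 2.0 h |

| run | time / min | starting material / % | target / % |
|---|---|---|---|
| oak | 15.0 | 25.7 | 28.6 |
| oak | 40.0 | 7.4 | 38.0 |
| oak | 80.0 | 5.0 | 41.1 |
| oak | 120 | 1.3 | 42.6 |
| maple | 15.0 | 28.1 | 28.6 |
| maple | 40.0 | 11.8 | 40.7 |
| maple | 80.0 | 7.2 | 44.2 |
| maple | 120 | 4.0 | 44.3 |
| larch | 30.0 | 15.5 | 39.0 |
| larch | 60.0 | 6.4 | 46.6 |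
| larch | 90.0 | 6.9 | 48.4 |
| larch | 120 | 3.4 | 50.7 |

(standard deviation of a reading: 1 percentage point)

- what has gone from starting material into another species counts as reacted, even if it can come back

- part of the starting material that has reacted at the end, grey
- part of the starting material that has reacted at the end, red
- part of the starting material that has reacted at the end, blue
- what raising the equivalents of scavenger from its lowest to its highest value here does to the part of the starting material that has reacted (changes below 5 percentage points count as none) (it rises / no change / it falls)

The bench rule says a first-order loss keeps its half-life. Oak and maple average 26.9% left at 15.0 min, which gives a half-life of 7.92 min. Carried to 40.0 min, that half-life leaves 3.02%, but the same two runs average 9.60% there, 3.18 times as much, so the rule stops working between those two readings. Beyond them I use the tail halving time, the half-life of the late decay, in which the starting material left halves from 40.0 min onward: going from 9.60% to 2.90% gives 46.3 min, 5.85 times the early value. Grey, red and blue are charged like the earlier runs and read at 2.0 h, so I commit to 97.1% reacted in each, with no change across the scavenger range.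

The forecast gives 96.5% for grey, 97.3% for red and 96.6% for blue, a little apart where I keep one number, and agrees with me on the trend: “The change is well under 5 points, so the trend is no change.”

The flasks give 96.7% for grey, 96.9% for red and 96.2% for blue, with no change (−0.25 points).

    starting material ⇌ target + released group (K = 0.110 M, k = 5.90 × 10⁻⁴ s⁻¹)
    starting material + released group ⇌ idle adduct, settled at all times (K = 13000 M⁻¹)
    scavenger + released group → scavenged by-product (k = 0.600 M⁻¹ s⁻¹)
    starting material + protic impurity → quenched substrate (k = 0.0240 M⁻¹ s⁻¹)
    target → over-reaction product (k = 5.20 × 10⁻⁵ s⁻¹)

At 2.00 h blue has 3.8% of its starting material left, 0.90 points above the 2.90% I took from the readings, and what counts as reacted in blue is not all target, which stands at 46.0%. The neighbour is blue read at 50 min. Starting from the oak and maple mean of 9.60% at 40.0 min and running 10.0 min along the tail of 46.3 min leaves 8.27%, so 91.7% reacted; that neighbour of blue has 8.4% of its starting material left, unbound, and has reacted 91.6%.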